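**Retrosynthetic overview** (ring A = methoxy-bearing ring, ring B = meta-phenylene, ring C = phenol ring, ring D = para-phenylene)
- Target 21 comes from its O-isopropyl ether 19 with BCl3; the isopropyl group distinguishes the ring C oxygen from the ring A methoxy group.
- Feature used: the ether oxygen on C-3 of ring C is bonded to C-4 of ring D, para to the CH2CH2 link to ring A. That is the carbon which carries the carboxyl group in a 4-(2-arylethyl)benzoate, so the 18-membered ether 19 is the 19-membered aryl benzoate 18 minus CO (nickel-mediated extrusion).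
- Lactone 18 comes from seco acid 16 by phenolic macrolactonization (O-3 of ring C onto the ring D carboxyl group).
- Acid 16 comes from two Wittig olefinations and one hydrogenation/debenzylation that attach ring D (ylide from 4) and ring C (aldehyde 12 from 10) to the A–B diaryl ether 3, itself made by fluoride displacement on 1 with 2.
- Ring order: the 19-membered lactone is closed first (step 10) and contracted to the 18-membered ring of the target (step 11); no other ring is formed.

Key step: step 11

Remark: the target has no stereocentre; stilbenes 7, 9 and 14 are carried forward as E/Z mixtures because both double bonds are hydrogenated in step 8.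

**Route**

Step 1
Reactants: 1 2-fluoro-3-methoxybenzaldehyde; 2 3-hydroxybenzyl alcohol
Product: 3 2-[3-(hydroxymethyl)phenoxy]-3-methoxybenzaldehyde
Conditions: K2CO3 (1.5 equiv), DMAc, 120 °C
Reagents that add atoms: none
Why: Nucleophilic aromatic substitution of the fluoride activated by the ortho formyl group should occur with the phenoxide, which carbonate forms selectively over the much less acidic benzylic alcohol.

Step 2
Reactants: 4 methyl 4-(bromomethyl)benzoate
Product: 5 [4-(methoxycarbonyl)benzyl]triphenylphosphonium bromide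
Conditions: PPh3, toluene, reflux
Reagents that add atoms: triphenylphosphine, c1ccc(cc1)P(c1ccccc1)c1ccccc1
Why: SN2 quaternization of triphenylphosphine by a primary benzylic bromide should give the salt, which precipitates from toluene.

Step 3
Reactants: 3 2-[3-(hydroxymethyl)phenoxy]-3-methoxybenzaldehyde; 5 [4-(methoxycarbonyl)benzyl]triphenylphosphonium bromide
Product: 7 methyl 4-[2-{2-[3-(hydroxymethyl)phenoxy]-3-methoxyphenyl}ethenyl]benzoate (E/Z mixture), via phosphorus ylide 6 (not isolated)
Conditions: K2CO3, 18-crown-6 (cat.), CH2Cl2, reflux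
Reagents that add atoms: none
Why: Wittig olefination of the aryl aldehyde with a semi-stabilized benzylic ylide generated by solid carbonate under phase-transfer conditions should leave the methyl ester and the free benzylic alcohol untouched.

Step 4
Reactants: 7 methyl 4-[2-{2-[3-(hydroxymethyl)phenoxy]-3-methoxyphenyl}ethenyl]benzoate
Product: 9 {3-[2-methoxy-6-[2-(4-(methoxycarbonyl)phenyl)ethenyl]phenoxy]benzyl}triphenylphosphonium bromide (E/Z mixture), via benzylic bromide 8 (not isolated)
Conditions: PPh3·HBr, MeCN, reflux
Reagents that add atoms: triphenylphosphine hydrobromide, c1ccc(cc1)[PH+](c1ccccc1)c1ccccc1.[Br-]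
Why: Acid-promoted substitution of the benzylic alcohol by bromide followed by SN2 quaternization of triphenylphosphine, the usual one-pot conversion of benzylic alcohols into benzylphosphonium bromides, should spare the ester and the stilbene.

Step 5
Reactants: 10 3,4-dihydroxybenzaldehyde
Product: 11 3-hydroxy-4-isopropoxybenzaldehyde
Conditions: 2-bromopropane (1.1 equiv), K2CO3 (1.0 equiv), DMF, 50 °C
Reagents that add atoms: 2-bromopropane, CC(C)Br
Why: Williamson alkylation with one equivalent of base should occur at the 4-hydroxyl, which is the more acidic one because it is para to the formyl group.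

Step 6
Reactants: 11 3-hydroxy-4-isopropoxybenzaldehyde
Product: 12 3-(benzyloxy)-4-isopropoxybenzaldehyde
Conditions: BnBr, K2CO3, DMF, 50 °C
Reagents that add atoms: benzyl bromide, BrCc1ccccc1
Why: Williamson benzylation of the remaining phenol masks it for the Wittig step with a group that the later hydrogenation removes.

Step 7
Reactants: 9 {3-[2-methoxy-6-[2-(4-(methoxycarbonyl)phenyl)ethenyl]phenoxy]benzyl}triphenylphosphonium bromide; 12 3-(benzyloxy)-4-isopropoxybenzaldehyde
Product: 14 methyl 4-[2-{2-[3-(2-{3-(benzyloxy)-4-isopropoxyphenyl}ethenyl)phenoxy]-3-methoxyphenyl}ethenyl]benzoate (mixture of double-bond isomers), via phosphorus ylide 13 (not isolated)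
Conditions: K2CO3, 18-crown-6 (cat.), CH2Cl2, reflux
Reagents that add atoms: none
Why: A second Wittig olefination of a benzylic ylide with an electron-rich aryl aldehyde under the same mild carbonate conditions should join ring C without harming the methyl ester.

Step 8
Reactants: 14 methyl 4-[2-{2-[3-(2-{3-(benzyloxy)-4-isopropoxyphenyl}ethenyl)phenoxy]-3-methoxyphenyl}ethenyl]benzoate
Product: 15 methyl 4-[2-{2-[3-(2-{3-hydroxy-4-isopropoxyphenyl}ethyl)phenoxy]-3-methoxyphenyl}ethyl]benzoate
Conditions: H2 (1 atm), 10% Pd/C, EtOAc/MeOH, rt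
Reagents that add atoms: none
Why: Catalytic hydrogenation should saturate both stilbene double bonds and hydrogenolyse the benzyl ether in one operation, while the aryl ethers, the isopropyl ether and the ester are inert.

Step 9
Reactants: 15 methyl 4-[2-{2-[3-(2-{3-hydroxy-4-isopropoxyphenyl}ethyl)phenoxy]-3-methoxyphenyl}ethyl]benzoate
Product: 16 4-[2-{2-[3-(2-{3-hydroxy-4-isopropoxyphenyl}ethyl)phenoxy]-3-methoxyphenyl}ethyl]benzoic acid
Conditions: LiOH, THF/MeOH/H2O, 50 °C; then 1 M HCl
Reagents that add atoms: lithium hydroxide, [Li+].[OH-]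
Why: Saponification of the methyl benzoate by acyl substitution with hydroxide should give the seco acid after acidification, no other group being base-labile.

Step 10
Reactants: 16 4-[2-{2-[3-(2-{3-hydroxy-4-isopropoxyphenyl}ethyl)phenoxy]-3-methoxyphenyl}ethyl]benzoic acid
Product: 18 19-membered macrocyclic aryl benzoate (ring C O-3 acylated by the ring D carboxyl group; isopropyl ether on ring C), via O-acylisourea 17 (not isolated)
Conditions: DCC, DMAP, DMAP·HCl, CHCl3, reflux, syringe-pump addition of 16 (final concentration about 1 mM)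
Reagents that add atoms: none
Why: Carbodiimide macrolactonization under Keck conditions (Steglich acyl transfer through DMAP to a phenol, with DMAP·HCl suppressing N-acylurea formation) at high dilution should close the strain-free 19-membered aryl ester.

Step 11
Reactants: 18 19-membered macrocyclic aryl benzoate
Product: 19 O-isopropyl 18-membered macrocyclic bis(bibenzyl) diaryl ether
Conditions: Ni(cod)2 (20 mol%), 3,4-bis(dicyclohexylphosphino)thiophene (dcypt, 40 mol%), K3PO4 (1.5 equiv), mesitylene (5 mM), 150 °C, slow argon sweep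
Reagents that add atoms: none
Why: Proposed new method: zerovalent nickel carrying the bulky, electron-rich chelating diphosphine dcypt should add oxidatively into the acyl–oxygen bond of aryl benzoate 18 to give a 20-membered acyl nickel aryloxide, which de-inserts and loses CO to a 19-membered aryl nickel aryloxide and then forms the bond between C-4 of ring D and the ring C oxygen by reductive elimination, releasing 19 and the catalyst. The closest known reaction type is the nickel- or palladium-catalysed decarbonylative etherification of aryl esters of mostly azine carboxylic acids to diaryl ethers, which has not been shown for a simple 4-alkylbenzoate or as a ring contraction. The 18-membered ring is closed by ring contraction, that is by carbon–oxygen reductive elimination inside a nickelacycle, so both ends stay on one metal and oligomerization has no intermolecular step to start from; no stereocentre is formed. The step needs insertion at the acyl–oxygen bond and not at the aryl–oxygen bonds of the ester, the diaryl ether or the methyl and isopropyl ethers; the ester is the only carbonyl-activated carbon–oxygen bond in 18 and its benzoyl group is unhindered, whereas the ethers are unactivated and the aryl carbon on the oxygen side of the ester is flanked by the isopropoxy group. Sweeping out CO at 150 °C should keep the catalyst from being held as a nickel carbonyl and help the aryl–oxygen reductive elimination, which is expected to be the slow step for this electron-neutral aryl group.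

Step 12
Reactants: 19 O-isopropyl 18-membered macrocyclic bis(bibenzyl) diaryl ether
Product: 21 target macrocycle CNP0309263.0 (free phenol on ring C), via aryloxydichloroborane 20 (not isolated)
Conditions: BCl3 (3 equiv), CH2Cl2, −78 to 0 °C; then H2O
Reagents that add atoms: none
Why: Lewis acid dealkylation with BCl3 should cleave the secondary isopropyl aryl ether, which ionizes readily, much faster than the methyl ether on ring A or the diaryl ethers.

**Compound list**

1 | 2-fluoro-3-methoxybenzaldehyde | COc1cccc(C=O)c1F | starting material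
2 | 3-hydroxybenzyl alcohol | OCc1cccc(O)c1 | starting material
3 | 2-[3-(hydroxymethyl)phenoxy]-3-methoxybenzaldehyde | COc1cccc(C=O)c1Oc1cccc(CO)c1 | intermediate
4 | methyl 4-(bromomethyl)benzoate | COC(=O)c1ccc(CBr)cc1 | starting material
5 | [4-(methoxycarbonyl)benzyl]triphenylphosphonium bromide | COC(=O)c1ccc(C[P+](c2ccccc2)(c2ccccc2)c2ccccc2)cc1.[Br-] | intermediate
6 | [4-(methoxycarbonyl)benzylidene]triphenylphosphorane (ylide, not isolated) | COC(=O)c1ccc(C=P(c2ccccc2)(c2ccccc2)c2ccccc2)cc1 | intermediate
7 | methyl 4-[2-{2-[3-(hydroxymethyl)phenoxy]-3-methoxyphenyl}ethenyl]benzoate (E/Z mixture) | COC(=O)c1ccc(C=Cc2cccc(OC)c2Oc2cccc(CO)c2)cc1 | intermediate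
8 | methyl 4-[2-{2-[3-(bromomethyl)phenoxy]-3-methoxyphenyl}ethenyl]benzoate (E/Z mixture, not isolated) | COC(=O)c1ccc(C=Cc2cccc(OC)c2Oc2cccc(CBr)c2)cc1 | intermediate
9 | {3-[2-methoxy-6-[2-(4-(methoxycarbonyl)phenyl)ethenyl]phenoxy]benzyl}triphenylphosphonium bromide (E/Z mixture) | COC(=O)c1ccc(C=Cc2cccc(OC)c2Oc2cccc(C[P+](c3ccccc3)(c3ccccc3)c3ccccc3)c2)cc1.[Br-] | intermediate
10 | 3,4-dihydroxybenzaldehyde | O=Cc1ccc(O)c(O)c1 | starting material
11 | 3-hydroxy-4-isopropoxybenzaldehyde | CC(C)Oc1ccc(C=O)cc1O | intermediate
12 | 3-(benzyloxy)-4-isopropoxybenzaldehyde | CC(C)Oc1ccc(C=O)cc1OCc1ccccc1 | intermediate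
13 | ylide of phosphonium salt 9 (E/Z mixture, not isolated) | COC(=O)c1ccc(C=Cc2cccc(OC)c2Oc2cccc(C=P(c3ccccc3)(c3ccccc3)c3ccccc3)c2)cc1 | intermediate
14 | methyl 4-[2-{2-[3-(2-{3-(benzyloxy)-4-isopropoxyphenyl}ethenyl)phenoxy]-3-methoxyphenyl}ethenyl]benzoate (mixture of double-bond isomers) | COC(=O)c1ccc(C=Cc2cccc(OC)c2Oc2cccc(C=Cc3ccc(OC(C)C)c(OCc4ccccc4)c3)c2)cc1 | intermediate
15 | methyl 4-[2-{2-[3-(2-{3-hydroxy-4-isopropoxyphenyl}ethyl)phenoxy]-3-methoxyphenyl}ethyl]benzoate | COC(=O)c1ccc(CCc2cccc(OC)c2Oc2cccc(CCc3ccc(OC(C)C)c(O)c3)c2)cc1 | intermediate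
16 | 4-[2-{2-[3-(2-{3-hydroxy-4-isopropoxyphenyl}ethyl)phenoxy]-3-methoxyphenyl}ethyl]benzoic acid | OC(=O)c1ccc(CCc2cccc(OC)c2Oc2cccc(CCc3ccc(OC(C)C)c(O)c3)c2)cc1 | intermediate
17 | O-acylisourea from acid 16 and dicyclohexylcarbodiimide (not isolated) | CC(C)Oc1ccc(CCc2cccc(Oc3c(OC)cccc3CCc3ccc(cc3)C(=O)OC(=NC3CCCCC3)NC3CCCCC3)c2)cc1O | intermediate
18 | 19-membered macrocyclic aryl benzoate, isopropyl ether on ring C | COc1cccc2c1Oc1cccc(c1)CCc1ccc(OC(C)C)c(c1)OC(=O)c1ccc(cc1)CC2 | intermediate
19 | O-isopropyl 18-membered macrocyclic bis(bibenzyl) diaryl ether | COc1cccc2c1Oc1cccc(c1)CCc1ccc(OC(C)C)c(c1)Oc1ccc(cc1)CC2 | intermediate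
20 | aryloxydichloroborane of the macrocyclic phenol (not isolated) | COc1cccc2c1Oc1cccc(c1)CCc1ccc(OB(Cl)Cl)c(c1)Oc1ccc(cc1)CC2 | intermediate
21 | CNP0309263.0 | COc1cccc2c1Oc1cccc(c1)CCc1ccc(O)c(c1)Oc1ccc(cc1)CC2 | target

**Step count**

Total: 12 steps. Longest linear sequence: 9 steps (steps 1, 3, 4, 7, 8, 9, 10, 11, 12).

**Steps most likely to fail**

1. Step 11 (proposed new method). The aryl nickel aryloxide may not undergo aryl–oxygen reductive elimination, so the lactone is recovered or is protodecarbonylated to a ring-opened arene and phenol, or the catalyst is poisoned by retained CO.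
 Fallback, by known chemistry, setting out from 3 and coming back at 19: the ring C–O–ring D ether is made by copper catalysis and the 18-membered ring is closed at the ring B/ring C bridge by an intramolecular Wittig reaction. Aldehyde 3 is condensed with the ylide of purchased (4-bromobenzyl)triphenylphosphonium bromide (K2CO3, 18-crown-6, CH2Cl2, reflux) to give {3-[2-[2-(4-bromophenyl)ethenyl]-6-methoxyphenoxy]phenyl}methanol F1. Ullmann coupling of this aryl bromide with phenol 11 (CuI, N,N-dimethylglycine hydrochloride, Cs2CO3, dioxane, 90 °C) should give 3-{4-[2-{2-[3-(hydroxymethyl)phenoxy]-3-methoxyphenyl}ethenyl]phenoxy}-4-isopropoxybenzaldehyde F2. PPh3·HBr in refluxing MeCN converts its benzylic alcohol into the formyl-bearing phosphonium bromide F3. Slow addition of that salt to NaOMe in CH2Cl2 at high dilution closes the ring to the macrocyclic bis-stilbene F4. Hydrogenation (H2, Pd/C, EtOAc) saturates both double bonds and gives 19, which continues with step 12.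

2. Step 10. Intermolecular esterification may outrun ring closure and give dimers and oligomers, or the activated acid may rearrange to the N-acylurea before the hindered phenol attacks.
 Fallback, setting out from 7 and coming back at 18: the aryl ester is formed intermolecularly and the 19-membered ring is closed at the ring B/ring C bridge by McMurry coupling. Alcohol 7 is oxidized (MnO2, CH2Cl2, rt) to methyl 4-[2-{2-(3-formylphenoxy)-3-methoxyphenyl}ethenyl]benzoate F5. Its ester is hydrolysed (LiOH, THF/H2O, rt; then HCl) to 4-[2-{2-(3-formylphenoxy)-3-methoxyphenyl}ethenyl]benzoic acid F6. Steglich esterification with phenol 11 (EDC·HCl, DMAP, CH2Cl2) gives the dialdehyde 5-formyl-2-isopropoxyphenyl 4-[2-{2-(3-formylphenoxy)-3-methoxyphenyl}ethenyl]benzoate F7. Intramolecular McMurry coupling (TiCl4, Zn, pyridine, THF, reflux, slow addition) should give the macrocyclic diene lactone F8. Hydrogenation (H2, Pd/C, EtOAc) of both double bonds returns to 18.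

3. Step 1. Displacement at the fluorine-bearing carbon, which is flanked by the formyl and methoxy groups, may be slow, and the aldehyde may degrade at the temperature needed.
 Fallback, setting out from 2 and coming back at 3: Ullmann coupling of 2 with purchased 2-bromo-3-methoxybenzaldehyde (CuI, N,N-dimethylglycine hydrochloride, Cs2CO3, dioxane, 90 °C), in which the ortho formyl group assists the copper insertion, gives 3 directly.

Further compounds
F1 | step 11 | {3-[2-[2-(4-bromophenyl)ethenyl]-6-methoxyphenoxy]phenyl}methanol (E/Z mixture) | COc1cccc(C=Cc2ccc(Br)cc2)c1Oc1cccc(CO)c1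
F2 | step 11 | 3-{4-[2-{2-[3-(hydroxymethyl)phenoxy]-3-methoxyphenyl}ethenyl]phenoxy}-4-isopropoxybenzaldehyde (E/Z mixture) | COc1cccc(C=Cc2ccc(Oc3cc(C=O)ccc3OC(C)C)cc2)c1Oc1cccc(CO)c1
F3 | step 11 | {3-[2-[2-{4-(5-formyl-2-isopropoxyphenoxy)phenyl}ethenyl]-6-methoxyphenoxy]benzyl}triphenylphosphonium bromide (E/Z mixture) | COc1cccc(C=Cc2ccc(Oc3cc(C=O)ccc3OC(C)C)cc2)c1Oc1cccc(C[P+](c2ccccc2)(c2ccccc2)c2ccccc2)c1.[Br-]
F4 | step 11 | O-isopropyl 18-membered macrocyclic bis-stilbene (mixture of double-bond isomers) | COc1cccc2c1Oc1cccc(c1)C=Cc1ccc(OC(C)C)c(c1)Oc1ccc(cc1)C=C2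
F5 | step 10 | methyl 4-[2-{2-(3-formylphenoxy)-3-methoxyphenyl}ethenyl]benzoate (E/Z mixture) | COC(=O)c1ccc(C=Cc2cccc(OC)c2Oc2cccc(C=O)c2)cc1
F6 | step 10 | 4-[2-{2-(3-formylphenoxy)-3-methoxyphenyl}ethenyl]benzoic acid (E/Z mixture) | OC(=O)c1ccc(C=Cc2cccc(OC)c2Oc2cccc(C=O)c2)cc1
F7 | step 10 | 5-formyl-2-isopropoxyphenyl 4-[2-{2-(3-formylphenoxy)-3-methoxyphenyl}ethenyl]benzoate (E/Z mixture) | CC(C)Oc1ccc(C=O)cc1OC(=O)c1ccc(C=Cc2cccc(OC)c2Oc2cccc(C=O)c2)cc1
F8 | step 10 | 19-membered macrocyclic diene aryl benzoate (mixture of double-bond isomers) | COc1cccc2c1Oc1cccc(c1)C=Cc1ccc(OC(C)C)c(c1)OC(=O)c1ccc(cc1)C=C2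
F0 | step 1 | none | none
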